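The readings are calculated from invented constants; the scatter is artificial.

In a one-step world each percent of starting material lost is a percent of target. The spring flask shows otherwise: at 480 min it holds 43 % starting material, 30 % target and 27.0 % in a form that no reading shows.

in all of them: starting material 0.20 M; gas 130 mM (held)

|  | second substrate | temperature | remark | time |
|---|---|---|---|---|
| spring | 0.10 M | 25 °C | the very flask that is asked about, followed so far |  |
| dusk | 0.10 M | 10 °C | run made earlier |  |
| flask | 0.100 M | 25 °C |  | 8.0 h |

| run | time / min | target / % | starting material / % |
|---|---|---|---|
| spring | 40.0 | 30 | 56 |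
| spring | 120 | 32 | 44 |
| spring | 240 | 30 | 41 |
| spring | 360 | 32 | 44 |
| spring | 480 | 30 | 43 |
| dusk | 80.0 | 22 | 71 |
| dusk | 240 | 44 | 42 |
| dusk | 480 | 51 | 32 |
| dusk | 720 | 51 | 27 |
| dusk | 900 | 47 | 27 |

(each reading ± 1.5 percentage points)

- birch: change nothing and wait 8.0 h more
- ash: at 8.0 h take out 90 % of the target then present, then wait 8.0 h
- elm: at 8.0 h raise the temperature by 20 K, then wait 8.0 h
- maple: at 8.0 h add starting material, 50.0 % of the amount charged, then wait 8.0 h

- removed target is counted in
- at the start none of the gas is in solution
- additions bring no volume worth counting

- target, in percent of the starting material first charged, at 8.0 h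
- the option that brings most further target ("none" if no option brings more than 2 percentage points) (birch / ash / elm / maple / none)
- target present, with what was taken out counted in, in percent of the starting material first charged, after ash
- target present, with what was taken out counted in, in percent of the starting material first charged, after maple

From 120 min to 480 min the spring readings stay flat within their scatter, with starting material left over, while the colder dusk run, from the same charge, carries target up to 51 %. So I read the spring stop as a balance, and I took two amounts: target on the plateau, and the whole pool of starting material in whatever form, which is the charge. Their ratio read 31.0 % in spring: the settled share. With the gas held, I bet that this share stays put at one temperature, with second substrate a bystander. The dusk readings of target from 480 min on average 49.7 %, but starting material in that run was still falling, from 32 % to 27 %, so I took this figure as a reading from a run not shown to have settled.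

The wait of 8.0 h is longer than the 120 min spring needed, by a factor of 4.00, so I expected thermodynamic control, with target returning to share times pool. Birch then gains nothing, and I expected elm to lose, since the spring share stands lower than the target read in the colder dusk run. Ash leaves a pool of 72.1 % and reaches 50.3 % with the removed target counted in. Maple enlarges the pool to 150 % and reaches 46.5 %. I committed to 31.0 % now, and to ash.

The forecast gave 31 %, ash, 40.5 % after ash and 37 % after maple, reading dusk's plateau as “the limit set by the second substrate”. Its two yields stand below mine.

The flask gave 31.8 % at 8.0 h, and ash was best at 51.3 %, with 47.7 % after maple.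

    second substrate + coupling partner ⇌ second product (K = 6.90 M⁻¹, k = 0.0110 M⁻¹ min⁻¹, Ea = 73.0 kJ mol⁻¹, ΔH = −47.0 kJ mol⁻¹)
    starting material + coupling partner ⇌ target (K = 5.80 M⁻¹, k = 0.140 M⁻¹ min⁻¹, Ea = 71.0 kJ mol⁻¹, ΔH = −38.0 kJ mol⁻¹)
    gas ⇌ coupling partner, rate k3*(csat - [coupling partner]) (kL = 1.70 min⁻¹)
    starting material ⇌ dormant form (K = 0.620, k = 0.00650 min⁻¹, Ea = 88.0 kJ mol⁻¹, ΔH = −39.0 kJ mol⁻¹)
    (constants at 25 °C)

In the flask at 480 min, the coupling of starting material with coupling partner has a relaxation half-life, both ways together and by this step alone, of 12.8 min, shorter than the 8.0 h; its backward rate is 100 % of its forward rate, and the settled share, read as 31.0 %, gives 46.5 % on maple's pool where the flask gives 47.7 %.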